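A straight logarithmic line can be ruled on past a knee that its readings never reached.

| flask | E | L | remark | time |
|---|---|---|---|---|
| eta | 0.050 M | 0.80 equiv | the very flask that is asked about, followed so far |  |
| alpha | 0.050 M | 1.2 equiv | run made earlier |  |
| flask | 0.050 M | 0.800 equiv |  | 6.0 min |

eta run (percent of the E charged)

| time / s | Z / % | E / % |
|---|---|---|
| 10.0 | 6.2 | 94.8 |
| 25.0 | 14.8 | 85.9 |
| 50.0 | 26.8 | 75.0 |
| 80.0 | 36.9 | 61.8 |

alpha run (percent of the E charged)

| time / min | Z / % | E / % |
|---|---|---|
| 0.200 | 7.2 | 93.1 |
| 0.417 | 13.2 | 85.7 |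
| 1.00 | 30.6 | 69.1 |
| 2.50 | 60.1 | 40.0 |

(scatter of a reading: 1 percentage point)

- what was read earlier has a scatter of 1 percentage point, one standard deviation

- concentration of Z at 6.0 min, in M
- concentration of E at 6.0 min, in M

In both runs the logarithm of E falls steadily, and the last readings give slopes:

eta run: 0.361 min⁻¹; alpha run: 0.367 min⁻¹

These match within the scatter at different charges of L, so this reckoning draws the flask with the alpha slope. E starts down at 0.0183 M min⁻¹, and E and Z cross after:

1.89 min

One power of ten of E takes 6.28 min. In the flask L is the limiting reagent, charged below E. Taking one L per Z, the knee comes when E has fallen by 0.699 of a power of ten: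

4.39 min

That is before the asked time. Beyond the knee the curve runs flat at the stop level, E charged less L charged:

0.0100 M

Flatness is this reckoning's commitment and no reading tests it, for the last readings stand with Z at 36.9% in the eta run and 60.1% in the alpha run, short of the L charged in each. Z should then stand at 0.0400 M.

The forecast gives 0.04 M of Z and 0.0062 M of E, below the stop level, holding that “E keeps decaying if activation is irreversible”.

The flask gives 0.0393 M of Z and 0.00993 M of E, with L at 0% of its charge.

    E ⇌ D (K = 0.00180, k = 0.370 min⁻¹)
    D ⇌ X (K = 0.350, k = 46.0 min⁻¹)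
    L + D → Z (k = 2.70 × 10⁵ L mol⁻¹ min⁻¹)
    L + X → Q (k = 2.30 × 10⁵ L mol⁻¹ min⁻¹)
    E → G (k = 3.30 × 10⁻⁴ min⁻¹)

The two part over E after the knee: at 60.0 min the flask still holds 0.00976 M. The neighbour charged with 0.480 equiv of L has its stop level at 0.0260 M, reached by the same reckoning after 1.78 min. At the asked time that neighbour holds 0.0259 M of E, with L at 0% of its charge, and 0.0234 M of Z.

Readings and results were computed on assumed constants; scatter was added.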